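**Assumption:** the target has no stereocentre and is achiral (symmetric dibenzyl ether), so "single enantiomer" sets no stereochemical task; the route delivers the one constitution drawn.

**Retrosynthetic overview**
1. Cut both benzylic C–O bonds of the symmetric ether: two identical C7 electrophiles (a 2-hydroxy-p-quinone methide) plus one molecule of water as the oxygen source.
2. The quinone methide is the tautomer of a 4-methyl-o-quinone, so the benzylic oxidation is paid for by the catechol/quinone couple and no separate C–H oxidation is needed.
3. The o-quinone comes from the tribrominated 4-methylcatechol, which comes from 4-methylcatechol by exhaustive ring bromination (all three free positions, no regiochemical question).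
4. No ring is constructed: both benzene rings are bought intact.
5. Forward: 4-methylcatechol 1 → tribromocatechol 2 → o-quinone 3 → (quinone methide 4 and benzyl alcohol 5, both in the flask) → ether 6.

**Route**

Step 1
Reactants: 1 4-methylcatechol (4-methylbenzene-1,2-diol)
Product: 2 3,4,6-tribromo-5-methylbenzene-1,2-diol
Conditions: Br2 (3.05 equiv), AcOH, 10 °C → rt, dark
Reagents that add atoms: bromine, BrBr
Why: Electrophilic aromatic bromination of a doubly activated catechol in which every free ring position is ortho or para to an OH, so three Br enter with no regiochemical choice (same reaction type as tetrabromocatechol from catechol); a reductive aqueous wash (Na2S2O4) at work-up returns any trace of over-oxidised quinone to 2.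

Step 2
Reactants: 2 3,4,6-tribromo-5-methylbenzene-1,2-diol
Product: 3 3,4,6-tribromo-5-methylcyclohexa-3,5-diene-1,2-dione
Conditions: PhI(OAc)2 (1.00 equiv), CH2Cl2, 0 °C, 20 min; evaporate, triturate with cold hexane (no aqueous work-up)
Reagents that add atoms: none
Why: Two-electron dehydrogenation of a catechol to its o-quinone by phenyliodine diacetate (ligand exchange at iodine, then loss of PhI); the fully substituted, o-bromanil-like quinone cannot dimerise or add nucleophiles at a ring CH, and the non-aqueous isolation removes all oxidant before step 3.

Step 3
Reactants: 3 3,4,6-tribromo-5-methylcyclohexa-3,5-diene-1,2-dione (two molecules per molecule of product)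
Product: 6 bis(2,3,6-tribromo-4,5-dihydroxybenzyl) ether, via quinone methide 4 (not isolated), via benzyl alcohol 5 (not isolated)
Conditions: H2O (0.50 equiv), Bu4N(O2CCMe3) (5 mol%), Me3CCO2H (20 mol%), catechol 2 (1.0 equiv, redox buffer, recovered), MeCN (0.1 M), Ar, dark, 25 → 40 °C
Reagents that add atoms: water, O
Why: Proposed new method: a redox-neutral isomerising hydro-etherification in which the pivalate/pivalic acid pair acts as a bifunctional proton shuttle, moving a proton from the bromine-acidified γ-methyl group of 3 to the conjugated carbonyl oxygen (vinylogous enolisation) to give the 2-hydroxy-p-quinone methide 4; rearomatisation then drives 1,6-addition of water at the exocyclic CH2 (first C–O bond, 5) and 1,6-addition of the primary OH of 5 to a second molecule of 4 (second C–O bond, 6), and with exactly 0.5 equiv of water the ether is the only product that balances the equation; C-alkylation is impossible because every ring position is substituted, aryl ethers from phenolic O-attack should re-ionise to 4 (acidic phenol as leaving group), and the added catechol 2 is intended to hold the quinone/catechol exchange on the side of 3 (the CH2OR-substituted product catechols should be the harder ones to oxidise, by an estimated 50 mV), so the products are not carried on to the aldehyde; closest known reaction type: tautomerisation of 4-alkyl-o-quinones to p-quinone methides followed by conjugate addition of water, and oxa-1,6-addition of alcohols to p-quinone methides.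

**Compound list**
1 | 4-methylcatechol (4-methylbenzene-1,2-diol) | Cc1ccc(O)c(O)c1 | starting material
2 | 3,4,6-tribromo-5-methylbenzene-1,2-diol | Cc1c(Br)c(Br)c(O)c(O)c1Br | intermediate
3 | 3,4,6-tribromo-5-methylcyclohexa-3,5-diene-1,2-dione | CC1=C(Br)C(=O)C(=O)C(Br)=C1Br | intermediate
4 | 2,3,5-tribromo-6-hydroxy-4-methylidenecyclohexa-2,5-dien-1-one | C=C1C(Br)=C(O)C(=O)C(Br)=C1Br | intermediate
5 | 3,4,6-tribromo-5-(hydroxymethyl)benzene-1,2-diol | OCc1c(Br)c(Br)c(O)c(O)c1Br | intermediate
6 | bis(2,3,6-tribromo-4,5-dihydroxybenzyl) ether | Oc1c(O)c(Br)c(COCc2c(Br)c(O)c(O)c(Br)c2Br)c(Br)c1Br | target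

**Total step count:** 3
**Longest linear sequence:** 3 steps (1 → 2 → 3 → 6; both halves of 6 come from the same intermediate 3)

**Steps most likely to fail**

Step 3 (the new isomerising hydro-etherification). Risks are quinone/catechol redox exchange that carries product on to 2,3,6-tribromo-4,5-dihydroxybenzaldehyde, C–C coupling of the deprotonated quinone methide, and sluggish tautomerisation. The fallback uses known chemistry only and sets out from 2. Ac2O in pyridine at rt gives 3,4,6-tribromo-5-methyl-1,2-phenylene diacetate F1. Wohl–Ziegler bromination (NBS, 2,2'-azobis(2-methylpropionitrile), PhCF3, 85 °C) gives 3,4,6-tribromo-5-(bromomethyl)-1,2-phenylene diacetate F2. LiOH in degassed THF/H2O at 0 °C, then dilute HCl, removes both acetates and hydrolyses the benzylic bromide (the freed para-phenoxide expels bromide and water in large excess adds). This comes back to the route at 5, now isolated. Compound 5 is then closed to 6 by ordinary acid-catalysed dehydrative homo-etherification of a p-hydroxybenzyl alcohol (p-toluenesulfonic acid monohydrate 5 mol%, MeNO2/toluene, 70 °C, azeotropic removal of water); the blocked ring positions exclude C-alkylation.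

Step 2 (oxidation to and isolation of the o-quinone). Risks are premature tautomerisation or decomposition of 3 on isolation and carry-over of oxidant into step 3. The fallback sets out from 2 and avoids an isolated quinone. Br2 (1.05 equiv) in AcOH at 70 °C, the classical side-chain bromination of fully ring-halogenated cresol-type phenols, gives 3,4,6-tribromo-5-(bromomethyl)benzene-1,2-diol F3, a storable benzylic bromide. F3 with solid NaHCO3 (1.1 equiv) and H2O (0.50 equiv) in MeCN at rt loses HBr by 1,6-elimination and so comes back to the route at 4, which goes on to 5 and 6 as in step 3. No quinone is present, so no redox buffer is needed.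

Step 1 (tribromination of the free catechol). Risks are over-oxidation by Br2, benzylic bromide by-products formed through the quinone, and an incomplete third bromination. The fallback sets out from 1 and brominates a protected ring. MeI and K2CO3 in refluxing acetone give 1,2-dimethoxy-4-methylbenzene F4. Br2 (3.3 equiv) with Fe powder (5 mol%) in CH2Cl2 at rt → 40 °C gives 1,2,4-tribromo-5,6-dimethoxy-3-methylbenzene F5. BBr3 in CH2Cl2 at −78 °C → rt, then water, cleaves both methyl ethers and comes back to the route at 2.

**Further compounds**
F1 | step 3 | 3,4,6-tribromo-5-methyl-1,2-phenylene diacetate | CC(=O)Oc1c(OC(C)=O)c(Br)c(C)c(Br)c1Br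
F2 | step 3 | 3,4,6-tribromo-5-(bromomethyl)-1,2-phenylene diacetate | CC(=O)Oc1c(OC(C)=O)c(Br)c(CBr)c(Br)c1Br
F3 | step 2 | 3,4,6-tribromo-5-(bromomethyl)benzene-1,2-diol | Oc1c(O)c(Br)c(CBr)c(Br)c1Br
F4 | step 1 | 1,2-dimethoxy-4-methylbenzene | COc1ccc(C)cc1OC
F5 | step 1 | 1,2,4-tribromo-5,6-dimethoxy-3-methylbenzene | COc1c(OC)c(Br)c(C)c(Br)c1Br
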